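| setting | amber | violet | flask |
|---|---|---|---|
| Z | 20 mM | 20 mM | 20 mM |
| E | 40 mM | 90 mM | 60.0 mM |
| G | 0.17 mM | 0.17 mM | 0.17 mM |
| remark | run made earlier | run made earlier |  |

| run | time / d | J / % |
|---|---|---|
| amber | 0.208 | 0 |
| amber | 0.333 | 0 |
| amber | 0.500 | 7 |
| amber | 0.833 | 15 |
| amber | 1.67 | 19 |
| amber | 2.50 | 29 |
| violet | 0.417 | 5 |
| violet | 0.833 | 18 |
| violet | 1.25 | 25 |
| violet | 1.67 | 41 |
| violet | 2.08 | 41 |
| violet | 2.50 | 51 |

(each reading ± 2 percentage points)

- what was read earlier has a scatter of 2 percentage points, one standard deviation
- no earlier run changes the charge of G; that part of a forecast is a guess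
- what has left Z counts as converted, also if it is not yet product

- apparent order in G when 50% of the Z are converted (percent change of the rate of making J for one percent more G charged)
- factor on the rate of making J when 50% of the Z are converted if G is charged twice over

At early times the rates of making J as read are 6.00 mM d⁻¹ in amber and 6.25 mM d⁻¹ in violet up to 0.833 d, and violet starts with 2.25 times the [E]. After that reading the rates as read are 1.68 mM d⁻¹ in amber and 3.96 mM d⁻¹ in violet, factors of 3.57 and 1.58 below the early ones, but each early rate is a difference of two close readings with a scatter of 2 percentage points on each, so I read no difference in slowing between the two runs from these factors. The last readings, at 2.50 d, stand further apart: J is 51% in violet and 29% in amber. From that pair I read the E exponent, the percent change in J made for one percent more E charged, 0.696. No run changes G, so as a guess I lend G this exponent, which gives a factor of 1.62 for doubled G.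

The forecast gives 0.9 (0.45 to 1.3) and 1.9 (1.35 to 2.5), on the ground that “For a catalyst the default is first order”; my order stands lower.

    2 G ⇌ Q, settled at all times (K = 4500 M⁻¹)
    G + X ⇌ L (K = 240 M⁻¹, k = 340 M⁻¹ h⁻¹)
    Z + G → G + X (k = 3600 M⁻¹ h⁻¹)
    E + L → G + J (k = 28.0 M⁻¹ h⁻¹)

The flask gives an order of 0.77 and a factor of 1.63 at 0.104 d, where J is being made at 2.66 mM d⁻¹. At that moment in the flask, one percent more on the rate constant of E + L to G + J, a partly rate-limiting step, raises the rate by 0.64 percent. The E exponent turns amber's mean rate up to 2.50 d, 2.32 mM d⁻¹, into 3.08 mM d⁻¹ for this flask, whose own mean rate up to 4.00 d is 2.98 mM d⁻¹.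

(The runs come from a simulation for an exercise, and the scatter is random.)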